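## Structural features

The target 19 is a flavanone. Ring A, a phloroglucinol-type benzene ring, is fused along C4a–C8a to the dihydropyranone ring C, which carries the ketone at C4 and the 4-hydroxyphenyl ring B at C2. Hydroxyl groups stand at C5, C7 and C4', and C6 carries an (E)-3,7-dimethylocta-1,6-dienyl chain joined through its C1''.

There are two stereocentres, C2 (S) in ring C and C3'' (S) in the chain. Ring A and five bonds separate them, neither has a stereocentre next to it, and neither can direct the other, so each must be set or imported on its own.

C2 is the fragile one: it is benzylic, bound to O1 and β to the ketone. Base (a C3 enolate, or a 4'-phenoxide pushing out O1) or strong acid opens ring C to the 2'-hydroxychalcone. Reclosure racemises C2 and, once O5 and O7 are both free, can also exchange C6 with C8 (Wessely–Moser-type).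

The chain is acid-sensitive: it has a trisubstituted C6''=C7'' alkene and a styrene flanked by two phenols that can add to it. Its stereocentre bears an allylic hydrogen that a metal hydride can move.

The real difficulty is regiochemical. C6 and C8 of a 5,7-dioxygenated ring A are almost equally nucleophilic, so neither direct C-alkenylation nor a chalcone-type ring closure gives reliable C6 selectivity.

The feature used here is that C6 lies para to C8a, the carbon that bears O1. If ring A is brought in as the O1 aryl ether of a phenol substituted at its 3-, 4- and 5-positions, the two carbons ortho to O1 (the future C4a and C8) are mirror images. Closing C4–C4a on either gives the same flavanone, and the 4-substituent (bromine) necessarily ends at C6.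

## Logic of the disconnections

19 ⇒ 18. The three acetyl–oxygen bonds at O5, O7 and O4' are cut. The last operation must neither form the 4'-phenoxide nor use acid, and aryl acetates are the phenol esters that leave at about pH 7. The gain is that all palladium chemistry is done on a protected, configurationally robust flavanone. The demand is a deacylation mild enough for C2 and for the diene.

18 ⇒ 16 + 17. The C6–C1'' bond is cut. The chain cannot pass through any acidic step, so it must arrive after them; 17 supplies the whole chain with C3'' already configured and with only one alkene that can insert. The gain is the removal of the chain and one stereocentre in a single cut. The forward step must put the aryl group on the terminal alkene carbon, eliminate toward C1'' to the E alkene, and keep a palladium hydride away from C3''.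

16 ⇒ 15. The acetyl–oxygen bonds are removed again, this time as the protection step. Free phenols beside the bromide would give a phenoxide-rich substrate that adds slowly to palladium and can open ring C under the amine base. The demand is complete acetylation, including the hydrogen-bonded O5–H, with a base too weak to ionise O4'–H.

15 ⇒ 13 (through 14). The two O–methyl bonds at O5 and O7 are restored, and the acetyl group on O4'. Methyl ethers make ring A nucleophilic enough for the ring closure and survive every step before it, but only a Lewis acid removes them, and the chain would not survive that; hence this cut lies before the chain is attached. The forward step must demethylate without opening ring C, which the electron-poor ring B is meant to secure.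

13 ⇒ 11 (through 12). The C4–C4a bond is cut, which opens ring C. This is the cut that the symmetry of ring A invites: in 11 the two carbons ortho to O1 are equivalent and the para carbon is blocked by bromine, so no regioisomer of 13 can form. The gain is an acyclic aryl ether with one stereocentre and no C6/C8 question. The forward step must acylate the arene without ionising the benzylic C2–O1 bond and without touching the bromide.

11 ⇒ 10. The tert-butyl–oxygen bond of the ester is restored. The acid must be set free by acid, because hydroxide would cleave the acetate on ring B and could expel the aryloxide from C2 (by E1cB elimination or, after loss of the acetate, through a quinone methide). The demand is an acidolysis in which the tert-butyl cation is trapped before it alkylates ring A.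

10 ⇒ 9 + 3. The O1–C2 bond is cut. This is the convergent junction of the ring A and ring B fragments, and a stereospecific SN2 substitution at C2 lets the configuration come from a carbinol made by catalysis. The gain is two small fragments, one of them achiral. The forward step must invert cleanly and must not eliminate toward the ester.

9 ⇒ 8. The C2–H bond is removed, giving the ketone. A prochiral aryl ketone next to an ester is a standard substrate for catalyst-controlled reduction; the demands are face selectivity and tolerance of the two esters.

8 ⇒ 4 + 5 (through 6 and 7). The C2–C3 bond between the aroyl carbon and the methylene carbon is cut. This is the ordinary two-carbon extension of an aromatic acid. The demand is a carbon nucleophile soft enough to leave the aryl acetate alone.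

3 ⇒ 1 (through 2). The C8a–O1 bond is replaced by C–H. In 1 the hydrogen para to bromine is the only one without an ortho neighbour, so a sterically controlled C–H functionalisation gives exactly the 3,4,5-pattern needed. The demand is that the aryl bromide survives.

## Other disconnections considered

Alternative 1: The cut is O1–C8a, the aryl ether bond of ring C. In the forward sense the open-chain bromo alcohol A2 has the S carbinol at the future C2, a silyl ether at C4 and the bromide on the future C8a. With Pd(OAc)2, a bulky biarylphosphine and a mild inorganic base it would undergo oxidative addition, form the arylpalladium alkoxide and close the six-membered ring by C–O reductive elimination, giving the 4-silyloxyflavan A1 with retention at C2.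
- In its favour: the carbinol is used as made, without a Mitsunobu inversion. No acid comes near the benzylic ether while the ring forms, so on the safety of C2 during ring closure this plan is the better one. The position of the bromine fixes the regiochemistry as surely as the symmetry argument does (equal). The chain is already in place, so no Heck reaction is needed on a flavanone (better on that point).
- Against it here: A2 is a hexasubstituted benzene in which bromine, the three-carbon tether, two acetal-protected oxygens and the chain must all be placed, so the C6/C8 problem is moved into the synthesis of A2 and not removed. A palladium alkoxide of a secondary alcohol can undergo β-hydride elimination, which would give a ketone and the reduced arene. After A1, C4 must be desilylated and oxidised, and three methoxymethyl ethers removed with acid in the presence of the diene; the chosen plan avoids exactly that exposure by ending with a neutral deacetylation.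
- Comparison: mechanistically this is an organometallic C–O coupling that tolerates the chain, whereas the chosen step is an electrophilic substitution that does not (hence the late chain). It needs three more operations after its key step and a longer route to A2, so it is expected to be longer overall.

Alternative 2: The cut goes through ring A itself: C4a–C5, C5–C6 and C7–C8, with C8–C8a made just before. Irradiation of the diazomethyl ketone A4 would give, by Wolff rearrangement, a vinylketene. This adds the siloxyalkyne A5 in a (2+2) cycloaddition; 4π opening of the cyclobutenone, 6π closure of the dienylketene and tautomerisation would give the silyl-protected flavanone A3 (Danheiser benzannulation).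
- In its favour: every substituent of ring A is placed by the connectivity of the two partners (chain from the alkyne carbon, O7 from the siloxy carbon, free O5–H from the ketene carbon), so the regiochemistry is as unambiguous as in the chosen plan (equal). The chain arrives without a palladium hydride near its allylic centre (better). There is no demethylation; the end game is a fluoride desilylation, gentler than BBr3 (better). The step forms three C–C bonds and a ring at once and is strongly convergent (better in bonds per step).
- Against it here: A4 is at once a vinylogous ester, a diazo ketone and a 2-aryl dihydropyranone that can open by retro-oxa-Michael reaction. Its enantioselective preparation (hetero-Diels–Alder reaction of a carboxyl-bearing siloxydiene, then conversion into the diazomethyl ketone) is long. A5 needs ynolate chemistry on an ester of the chain. Ultraviolet light could isomerise the E alkene of A5 or of A3, and the thermal stage needs heating.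
- Comparison: the chosen plan uses a simpler mechanism on a simpler substrate with closer precedent. The alternative's key step replaces steps 6 to 9, but each partner is expected to cost five or more steps, so the longest linear sequence is not shorter and the risk is concentrated in one little-precedented step.

Alternative 3: The cuts are O1–C2 and C3–C4. The salicylaldehyde A7 and the cinnamaldehyde A8, with a diarylprolinol silyl ether and an acid co-catalyst, would react by oxa-Michael addition of the phenol to the iminium ion, aldol reaction of the resulting enamine with the aryl aldehyde, and dehydration. This gives the 2H-chromene-3-carbaldehyde A6 (descriptor 2R by the sequence rule, same arrangement in space as C2 of 19).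
- In its favour: ring C and the C2 stereocentre are made in one catalytic step from two aldehydes, without a separate reduction or inversion. On convergence and on stereocentre economy this is better than the chosen key step, which creates no stereocentre. It keeps the same bromine and methoxy pattern, so its end game and its risks there are the same (equal).
- Against it here: A6 has a formyl carbon at C3 that 19 lacks, and a C3=C4 double bond with no oxygen at C4. Decarbonylation and a regioselective oxidation at C4 must follow, three or four redox operations next to an aryl bromide. 2-Aryl-2H-chromenes open reversibly to ortho-quinone methides by a 6π process, which threatens C2. The formyl group of A7 is flanked by a hydroxyl and a methoxy group, which should slow the aldol step.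
- Comparison: the chosen acylation delivers C4 at the correct oxidation level directly. The step economy gained in the alternative's key step is expected to be lost afterwards.

Key step: step 6

Remark on the chemistry: the 4'-oxygen is carried as an acetate and the carboxyl group as a tert-butyl ester, so that acid 11 is released by acid and the ring B ester leaves without a basic step; the skeletons of 11 and 13 and the bond made in step 6 are unaffected.

## Route

Step 1
Reactants: 1 2-bromo-1,3-dimethoxybenzene
Product: 3 4-bromo-3,5-dimethoxyphenol, via aryl pinacol boronate 2 (not isolated)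
Conditions: [Ir(OMe)(cod)]2 (1.5 mol%), dtbpy (3 mol%), B2pin2 (0.6 equiv), THF, 80 °C; then Oxone (KHSO5), acetone/H2O, rt
Reagents that add atoms: potassium peroxymonosulfate (active part of Oxone), [K+].[O-]S(=O)(=O)OO; bis(pinacolato)diboron, CC1(C)OB(OC1(C)C)B1OC(C)(C)C(C)(C)O1 (boron kept only in 2)
Why: Iridium-catalysed aromatic C–H borylation is sterically controlled, and in 1 only the C–H para to bromine has no ortho substituent, so boron should enter there; ipso-oxidation of the C–B bond in the same flask gives the phenol, and the aryl bromide is inert to the iridium catalyst.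

Step 2
Reactants: 4 4-acetoxybenzoic acid; 5 potassium 3-tert-butoxy-3-oxopropanoate
Product: 8 tert-butyl 3-(4-acetoxyphenyl)-3-oxopropanoate, via 4-acetoxybenzoyl chloride 6 (not isolated), via acylmalonic half-ester 7 (not isolated)
Conditions: (COCl)2, DMF (cat.), CH2Cl2, rt, evaporate; then 5, MgCl2, Et3N, MeCN, 0 °C → rt; aq. citric acid
Reagents that add atoms: oxalyl chloride, O=C(Cl)C(Cl)=O (chlorine kept only in 6)
Why: Acid chloride formation followed by C-acylation of the chelated magnesium enolate of the malonate half-ester (a decarboxylative Claisen-type condensation); acidification decarboxylates the β-keto acid 7, and neither triethylamine nor MgCl2 should attack the aryl acetate.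

Step 3
Reactants: 8 tert-butyl 3-(4-acetoxyphenyl)-3-oxopropanoate
Product: 9 tert-butyl (3R)-3-(4-acetoxyphenyl)-3-hydroxypropanoate
Conditions: RuCl(p-cymene)[(R,R)-TsDPEN] (1 mol%), HCO2H/Et3N 5:2, 30 °C
Reagents that add atoms: none
Why: Noyori–Ikariya asymmetric transfer hydrogenation: the ruthenium hydride and the ligand N–H deliver hydride and proton to the aryl ketone in an outer-sphere six-membered transition state with the aryl ring under the η6-arene, which by the usual model for aryl ketones should give the R carbinol with the (R,R) ligand; the acidic formate medium should leave the aryl acetate and the tert-butyl ester alone.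

Step 4
Reactants: 9 tert-butyl (3R)-3-(4-acetoxyphenyl)-3-hydroxypropanoate; 3 4-bromo-3,5-dimethoxyphenol
Product: 10 tert-butyl (3S)-3-(4-acetoxyphenyl)-3-(4-bromo-3,5-dimethoxyphenoxy)propanoate
Conditions: PPh3, DIAD, toluene, 0 °C → rt
Reagents that add atoms: none
Why: Mitsunobu etherification: the phenoxide displaces the alkoxyphosphonium group by SN2 with inversion, R to S; the acetoxy group on ring B disfavours benzylic ionisation, and the non-polar solvent and low temperature are chosen to hold back E2 elimination to the cinnamate.

Step 5
Reactants: 10 tert-butyl (3S)-3-(4-acetoxyphenyl)-3-(4-bromo-3,5-dimethoxyphenoxy)propanoate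
Product: 11 (3S)-3-(4-acetoxyphenyl)-3-(4-bromo-3,5-dimethoxyphenoxy)propanoic acid
Conditions: CF3CO2H/CH2Cl2 1:4, Et3SiH (2 equiv), 0 °C → rt; aqueous work-up
Reagents that add atoms: none
Why: Acidolysis of the tert-butyl ester by alkyl–oxygen cleavage, with the silane reducing the tert-butyl cation to isobutane before it can alkylate ring A; without hydroxide the acetate stays on and the aryloxide cannot be eliminated, and the benzylic ether, deactivated by the acetoxy group and the β-carboxyl group, should not ionise.

Step 6
Reactants: 11 (3S)-3-(4-acetoxyphenyl)-3-(4-bromo-3,5-dimethoxyphenoxy)propanoic acid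
Product: 13 (2S)-4'-acetoxy-6-bromo-5,7-dimethoxyflavanone, via mixed trifluoroacetic anhydride 12 (not isolated)
Conditions: (CF3CO)2O (3 equiv), CH2Cl2, 0 °C → rt
Reagents that add atoms: trifluoroacetic anhydride, O=C(OC(=O)C(F)(F)F)C(F)(F)F (acyl group kept only in 12)
Why: Trifluoroacetic anhydride converts the acid into the mixed anhydride 12, whose acyl carbon (or the acylium ion formed from it by loss of trifluoroacetate) is attacked by the ring A carbon ortho to O1, and loss of the proton from the σ-complex restores the arene: an intramolecular Friedel–Crafts acylation, the established way from 3-aryloxypropanoic acids to chroman-4-ones. Ring C closes as a six-membered ring by 6-exo attack at the acyl carbon (6-exo-trig on the anhydride carbonyl, 6-exo-dig if a free acylium ion is involved), with the arene bond C4a–C8a as the endocyclic partner; no other ring size is within reach of the three-atom tether. No stereocentre is formed; C2 only has to survive, and what protects it is the acetoxy group on ring B and the β-acyl group, which make the benzylic cation inaccessible, together with the absence of base, which excludes E1cB loss of the aryloxide. Regioselectivity needs no control: the two carbons ortho to O1 are exchanged by the mirror plane through O1 and the C–Br bond, and the para carbon is blocked by bromine, so either attack gives 13 with bromine at C6. The attacked carbon is ortho to O1, ortho to one methoxy group and para to the other, so the ring should react at 0 °C without a metal Lewis acid, which keeps the bromine from migrating and the methyl ethers and the acetate from cleaving. The chemoselectivity needed, ring closure ahead of intermolecular trifluoroacetylation of ring A, is secured by proximity, and the ketone formed deactivates the ring against a second acylation.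

Step 7
Reactants: 13 (2S)-4'-acetoxy-6-bromo-5,7-dimethoxyflavanone
Product: 15 (2S)-6-bromo-4',5,7-trihydroxyflavanone, via 4'-O-acetyl diol 14 (not isolated)
Conditions: BBr3 (6 equiv), CH2Cl2, −78 °C → rt; then MeOH, 0 °C → rt
Reagents that add atoms: none
Why: Boron tribromide cleavage of aryl methyl ethers (coordination at oxygen, bromide attack on methyl): chelation to the C4 carbonyl should release the O5 methyl first and the O7 methyl at room temperature, while the acetoxy group on ring B keeps C2–O1 from ionising. The methanolic HBr of the quench transesterifies the aryl acetate so that one triol results; any 14 that remains converges in step 8.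

Step 8
Reactants: 15 (2S)-6-bromo-4',5,7-trihydroxyflavanone
Product: 16 (2S)-4',5,7-triacetoxy-6-bromoflavanone
Conditions: Ac2O, pyridine, rt
Reagents that add atoms: acetic anhydride, CC(=O)OC(C)=O
Why: Acetylation of the three phenols with nucleophilic catalysis by pyridine, which is too weak a base to form the 4'-phenoxide, so ring C should stay closed; capping O5 and O7 removes the chalcone pathway and the phenoxide character that would slow oxidative addition in step 9.

Step 9
Reactants: 16 (2S)-4',5,7-triacetoxy-6-bromoflavanone; 17 (3S)-3,7-dimethylocta-1,6-diene
Product: 18 (2S)-4',5,7-triacetoxy-6-[(1E,3S)-3,7-dimethylocta-1,6-dien-1-yl]flavanone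
Conditions: Pd2(dba)3 (2.5 mol%), P(t-Bu)3·HBF4 (10 mol%), Cy2NMe (1.5 equiv), 17 (3 equiv), 1,4-dioxane, 80 °C
Reagents that add atoms: none
Why: Mizoroki–Heck reaction: oxidative addition of the bromide to zerovalent palladium, syn insertion of the monosubstituted alkene of 17 with the aryl group on the terminal carbon, and syn β-hydride elimination toward the benzylic hydrogen to the conjugated E alkene; the trisubstituted alkene is too hindered to insert. The bulky electron-rich phosphine and the amine base are chosen to strip HBr from the palladium hydride quickly, so that the allylic stereocentre, which the reaction does not touch, is not reached by chain walking.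

Step 10
Reactants: 18 (2S)-4',5,7-triacetoxy-6-[(1E,3S)-3,7-dimethylocta-1,6-dien-1-yl]flavanone
Product: 19 (2S)-6-[(1E,3S)-3,7-dimethylocta-1,6-dien-1-yl]-4',5,7-trihydroxyflavanone
Conditions: NH4OAc (10 equiv), MeOH/H2O 4:1, rt
Reagents that add atoms: none
Why: Ammonium acetate-promoted methanolysis of aryl acetates at about pH 7; no 4'-phenoxide is formed and no acid is present, so C2, the C6 substitution pattern and the diene should remain as they are.

## Compound list

1 | 2-bromo-1,3-dimethoxybenzene | COc1cccc(OC)c1Br | starting material
2 | 2-(4-bromo-3,5-dimethoxyphenyl)-4,4,5,5-tetramethyl-1,3,2-dioxaborolane | COc1cc(B2OC(C)(C)C(C)(C)O2)cc(OC)c1Br | intermediate (not isolated)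
3 | 4-bromo-3,5-dimethoxyphenol | COc1cc(O)cc(OC)c1Br | intermediate
4 | 4-acetoxybenzoic acid | CC(=O)Oc1ccc(cc1)C(=O)O | starting material
5 | potassium 3-tert-butoxy-3-oxopropanoate (potassium mono-tert-butyl malonate) | [K+].[O-]C(=O)CC(=O)OC(C)(C)C | starting material
6 | 4-acetoxybenzoyl chloride | CC(=O)Oc1ccc(cc1)C(Cl)=O | intermediate (not isolated)
7 | 2-(4-acetoxybenzoyl)-3-tert-butoxy-3-oxopropanoic acid (present as its magnesium carboxylate; configuration undefined) | CC(=O)Oc1ccc(cc1)C(=O)C(C(=O)O)C(=O)OC(C)(C)C | intermediate (not isolated)
8 | tert-butyl 3-(4-acetoxyphenyl)-3-oxopropanoate | CC(=O)Oc1ccc(cc1)C(=O)CC(=O)OC(C)(C)C | intermediate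
9 | tert-butyl (3R)-3-(4-acetoxyphenyl)-3-hydroxypropanoate | CC(C)(C)OC(=O)C[C@@H](O)c1ccc(OC(C)=O)cc1 | intermediate
10 | tert-butyl (3S)-3-(4-acetoxyphenyl)-3-(4-bromo-3,5-dimethoxyphenoxy)propanoate | CC(C)(C)OC(=O)C[C@H](Oc1cc(OC)c(Br)c(OC)c1)c1ccc(OC(C)=O)cc1 | intermediate
11 | (3S)-3-(4-acetoxyphenyl)-3-(4-bromo-3,5-dimethoxyphenoxy)propanoic acid | OC(=O)C[C@H](Oc1cc(OC)c(Br)c(OC)c1)c1ccc(OC(C)=O)cc1 | intermediate
12 | (3S)-3-(4-acetoxyphenyl)-3-(4-bromo-3,5-dimethoxyphenoxy)propanoic trifluoroacetic anhydride | FC(F)(F)C(=O)OC(=O)C[C@H](Oc1cc(OC)c(Br)c(OC)c1)c1ccc(OC(C)=O)cc1 | intermediate (not isolated)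
13 | (2S)-4'-acetoxy-6-bromo-5,7-dimethoxyflavanone; 4-[(2S)-6-bromo-5,7-dimethoxy-4-oxo-3,4-dihydro-2H-chromen-2-yl]phenyl acetate | COc1cc2c(c(OC)c1Br)C(=O)C[C@@H](c1ccc(OC(C)=O)cc1)O2 | intermediate
14 | 4-[(2S)-6-bromo-5,7-dihydroxy-4-oxo-3,4-dihydro-2H-chromen-2-yl]phenyl acetate | Oc1cc2c(c(O)c1Br)C(=O)C[C@@H](c1ccc(OC(C)=O)cc1)O2 | intermediate (not isolated)
15 | (2S)-6-bromo-4',5,7-trihydroxyflavanone; (2S)-6-bromo-5,7-dihydroxy-2-(4-hydroxyphenyl)-2,3-dihydro-4H-chromen-4-one | Oc1cc2c(c(O)c1Br)C(=O)C[C@@H](c1ccc(O)cc1)O2 | intermediate
16 | (2S)-4',5,7-triacetoxy-6-bromoflavanone; (2S)-2-(4-acetoxyphenyl)-6-bromo-4-oxo-3,4-dihydro-2H-chromene-5,7-diyl diacetate | CC(=O)Oc1cc2c(c(OC(C)=O)c1Br)C(=O)C[C@@H](c1ccc(OC(C)=O)cc1)O2 | intermediate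
17 | (3S)-3,7-dimethylocta-1,6-diene ((S)-β-citronellene) | CC(C)=CCC[C@H](C)C=C | starting material
18 | (2S)-2-(4-acetoxyphenyl)-6-[(1E,3S)-3,7-dimethylocta-1,6-dien-1-yl]-4-oxo-3,4-dihydro-2H-chromene-5,7-diyl diacetate | CC(C)=CCC[C@H](C)/C=C/c1c(OC(C)=O)cc2c(c1OC(C)=O)C(=O)C[C@@H](c1ccc(OC(C)=O)cc1)O2 | intermediate
19 | (2S)-6-[(1E,3S)-3,7-dimethylocta-1,6-dien-1-yl]-5,7-dihydroxy-2-(4-hydroxyphenyl)-2,3-dihydro-4H-chromen-4-one | CC(C)=CCC[C@H](C)/C=C/c1c(O)cc2c(c1O)C(=O)C[C@@H](c1ccc(O)cc1)O2 | target

## Step count and least certain steps

Total step count: 10. Longest linear sequence: 9 steps (steps 2 to 10, from 4); step 1 and the purchased diene 17 are convergent branches.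

Step 6 (key step). The most likely failures are partial loss of configuration at C2 by acid-induced heterolysis of the benzylic C2–O1 bond, and loss of material by elimination of the phenol from the activated acid. The cause is that activation of the carboxyl group also acidifies the C3 hydrogens while the aryloxide is a competent leaving group.
Fallback: it sets out from 3 and comes back at 13, and it sets C2 by catalyst control after the ring exists. C-acetylation of 3 at the free ortho carbon (Ac2O, BF3·OEt2, 0 °C → rt, O-acetylation then Fries shift; both ortho carbons are equivalent) would give 1-(3-bromo-6-hydroxy-2,4-dimethoxyphenyl)ethan-1-one F1. Condensation with N,N-dimethylformamide dimethyl acetal (toluene, 90 °C) would give the enaminone (2E)-1-(3-bromo-6-hydroxy-2,4-dimethoxyphenyl)-3-(dimethylamino)prop-2-en-1-one F2. Ring closure with loss of dimethylamine (aq. HCl, CH2Cl2, rt) would give 6-bromo-5,7-dimethoxy-4H-chromen-4-one F3. Asymmetric conjugate addition of (4-acetoxyphenyl)boronic acid F4 (Pd(OCOCF3)2, the enantiomer of the tert-butyl pyridine–oxazoline ligand that leads to the 2S series, NH4PF6, H2O, ClCH2CH2Cl, 60 °C) would then give 13. The catalyst stays divalent palladium throughout, so the aryl bromide is not engaged.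

Step 4. The most likely failure is E2 elimination from the alkoxyphosphonium ion to the cinnamate, because the hydrogens next to the ester are acidic and the benzylic carbon is hindered. A second risk is incomplete inversion through an ion-pair (SN1-like) substitution.
Fallback: it sets out from 3 and comes back at 11, using a carbinol with no acidifying group. 4-Formylphenyl acetate F5 would be allylated (Brown allylation) with the B-allyldiisopinocampheylborane enantiomer that gives the R carbinol (Et2O, −78 °C; ethanolamine work-up instead of alkaline peroxide, to keep the acetate), giving 4-[(1R)-1-hydroxybut-3-en-1-yl]phenyl acetate F6. Mitsunobu coupling with 3 under the conditions of step 4 would give 4-[(1S)-1-(4-bromo-3,5-dimethoxyphenoxy)but-3-en-1-yl]phenyl acetate F7. Lemieux–Johnson cleavage (OsO4 cat., NaIO4, 2,6-lutidine, dioxane/H2O) would give 4-[(1S)-1-(4-bromo-3,5-dimethoxyphenoxy)-3-oxopropyl]phenyl acetate F8, and Pinnick oxidation (NaClO2, NaH2PO4, 2-methylbut-2-ene, t-BuOH/H2O) would give 11. This also bypasses step 5.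

Step 7. The most likely failure is erosion of the C2 configuration, and with it C6/C8 exchange, by Lewis-acid-assisted opening of ring C during the slower demethylation at O7, which needs room temperature. A second risk is incomplete demethylation at O7.
Fallback: it sets out from 9 and comes back at 14, carrying ring A as ethers that leave at low temperature. 2-Bromobenzene-1,3-diol F9 would be alkylated (2-bromopropane, K2CO3, DMF, 60 °C) to 2-bromo-1,3-di(propan-2-yloxy)benzene F10. Borylation and oxidation as in step 1, through 2-[4-bromo-3,5-di(propan-2-yloxy)phenyl]-4,4,5,5-tetramethyl-1,3,2-dioxaborolane F11, would give 4-bromo-3,5-di(propan-2-yloxy)phenol F12. Mitsunobu coupling with 9 would give tert-butyl (3S)-3-(4-acetoxyphenyl)-3-[4-bromo-3,5-di(propan-2-yloxy)phenoxy]propanoate F13. Acidolysis would give (3S)-3-(4-acetoxyphenyl)-3-[4-bromo-3,5-di(propan-2-yloxy)phenoxy]propanoic acid F14. Ring closure through the mixed trifluoroacetic anhydride F15 would give (2S)-4'-acetoxy-6-bromo-5,7-di(propan-2-yloxy)flavanone F16, each operation under the conditions of steps 4 to 6. BCl3 (CH2Cl2, −78 → 0 °C) removes secondary alkyl groups by an ionising pathway much faster than methyl groups and should give 14. From there the acidic methanol treatment of step 7 leads to 15, or direct acetylation leads to 16.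

Step 9. The most likely failure is β-hydride elimination toward the tertiary allylic hydrogen, followed by re-addition of palladium hydride; this would move the double bond out of conjugation and erase the chain stereocentre. A second risk is slow oxidative addition at a bromide flanked by two acetoxy groups.
Fallback: it sets out from 17 and comes back at 18, fixing the alkene position before the flavanone is committed. A boryl-Heck reaction of 17 (B-chlorocatecholborane, Pd2(dba)3, a bulky trialkylphosphine, Cy2NMe, PhCF3, 70 °C) would give 2-[(1E,3S)-3,7-dimethylocta-1,6-dien-1-yl]-1,3,2-benzodioxaborole F17. Exchange with pinacol (rt) would give 2-[(1E,3S)-3,7-dimethylocta-1,6-dien-1-yl]-4,4,5,5-tetramethyl-1,3,2-dioxaborolane F18, which would be purified free of any allyl isomer. Suzuki–Miyaura coupling with 16 (Pd(OAc)2, SPhos, KF, THF/H2O, 40 °C) would give 18; transmetalation and reductive elimination involve no β-hydride step on the chain.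

## Further compounds

F1 | step 6 | 1-(3-bromo-6-hydroxy-2,4-dimethoxyphenyl)ethan-1-one | CC(=O)c1c(O)cc(OC)c(Br)c1OC
F2 | step 6 | (2E)-1-(3-bromo-6-hydroxy-2,4-dimethoxyphenyl)-3-(dimethylamino)prop-2-en-1-one | CN(C)/C=C/C(=O)c1c(O)cc(OC)c(Br)c1OC
F3 | step 6 | 6-bromo-5,7-dimethoxy-4H-chromen-4-one | COc1cc2occc(=O)c2c(OC)c1Br
F4 | step 6 | (4-acetoxyphenyl)boronic acid | CC(=O)Oc1ccc(cc1)B(O)O
F5 | step 4 | 4-formylphenyl acetate | CC(=O)Oc1ccc(C=O)cc1
F6 | step 4 | 4-[(1R)-1-hydroxybut-3-en-1-yl]phenyl acetate | C=CC[C@@H](O)c1ccc(OC(C)=O)cc1
F7 | step 4 | 4-[(1S)-1-(4-bromo-3,5-dimethoxyphenoxy)but-3-en-1-yl]phenyl acetate | C=CC[C@H](Oc1cc(OC)c(Br)c(OC)c1)c1ccc(OC(C)=O)cc1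
F8 | step 4 | 4-[(1S)-1-(4-bromo-3,5-dimethoxyphenoxy)-3-oxopropyl]phenyl acetate | O=CC[C@H](Oc1cc(OC)c(Br)c(OC)c1)c1ccc(OC(C)=O)cc1
F9 | step 7 | 2-bromobenzene-1,3-diol | Oc1cccc(O)c1Br
F10 | step 7 | 2-bromo-1,3-di(propan-2-yloxy)benzene | CC(C)Oc1cccc(OC(C)C)c1Br
F11 | step 7 | 2-[4-bromo-3,5-di(propan-2-yloxy)phenyl]-4,4,5,5-tetramethyl-1,3,2-dioxaborolane | CC(C)Oc1cc(B2OC(C)(C)C(C)(C)O2)cc(OC(C)C)c1Br
F12 | step 7 | 4-bromo-3,5-di(propan-2-yloxy)phenol | CC(C)Oc1cc(O)cc(OC(C)C)c1Br
F13 | step 7 | tert-butyl (3S)-3-(4-acetoxyphenyl)-3-[4-bromo-3,5-di(propan-2-yloxy)phenoxy]propanoate | CC(C)(C)OC(=O)C[C@H](Oc1cc(OC(C)C)c(Br)c(OC(C)C)c1)c1ccc(OC(C)=O)cc1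
F14 | step 7 | (3S)-3-(4-acetoxyphenyl)-3-[4-bromo-3,5-di(propan-2-yloxy)phenoxy]propanoic acid | OC(=O)C[C@H](Oc1cc(OC(C)C)c(Br)c(OC(C)C)c1)c1ccc(OC(C)=O)cc1
F15 | step 7 | (3S)-3-(4-acetoxyphenyl)-3-[4-bromo-3,5-di(propan-2-yloxy)phenoxy]propanoic trifluoroacetic anhydride | FC(F)(F)C(=O)OC(=O)C[C@H](Oc1cc(OC(C)C)c(Br)c(OC(C)C)c1)c1ccc(OC(C)=O)cc1
F16 | step 7 | (2S)-4'-acetoxy-6-bromo-5,7-di(propan-2-yloxy)flavanone | CC(C)Oc1cc2c(c(OC(C)C)c1Br)C(=O)C[C@@H](c1ccc(OC(C)=O)cc1)O2
F17 | step 9 | 2-[(1E,3S)-3,7-dimethylocta-1,6-dien-1-yl]-1,3,2-benzodioxaborole | CC(C)=CCC[C@H](C)/C=C/B1Oc2ccccc2O1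
F18 | step 9 | 2-[(1E,3S)-3,7-dimethylocta-1,6-dien-1-yl]-4,4,5,5-tetramethyl-1,3,2-dioxaborolane | CC(C)=CCC[C@H](C)/C=C/B1OC(C)(C)C(C)(C)O1
A1 | alternative 1 | (2S)-4-[(tert-butyldimethylsilyl)oxy]-6-[(1E,3S)-3,7-dimethylocta-1,6-dien-1-yl]-5,7-bis(methoxymethoxy)-2-[4-(methoxymethoxy)phenyl]chromane (C4 epimers) | CC(C)=CCC[C@H](C)/C=C/c1c(OCOC)cc2c(c1OCOC)C(O[Si](C)(C)C(C)(C)C)C[C@@H](c1ccc(OCOC)cc1)O2
A2 | alternative 1 | (1S)-3-{6-bromo-3-[(1E,3S)-3,7-dimethylocta-1,6-dien-1-yl]-2,4-bis(methoxymethoxy)phenyl}-3-[(tert-butyldimethylsilyl)oxy]-1-[4-(methoxymethoxy)phenyl]propan-1-ol (C3 epimers) | CC(C)=CCC[C@H](C)/C=C/c1c(OCOC)cc(Br)c(c1OCOC)C(O[Si](C)(C)C(C)(C)C)C[C@H](O)c1ccc(OCOC)cc1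
A3 | alternative 2 | (2S)-2-{4-[(tert-butyldimethylsilyl)oxy]phenyl}-6-[(1E,3S)-3,7-dimethylocta-1,6-dien-1-yl]-5-hydroxy-7-[(triisopropylsilyl)oxy]-2,3-dihydro-4H-chromen-4-one | CC(C)=CCC[C@H](C)/C=C/c1c(O[Si](C(C)C)(C(C)C)C(C)C)cc2c(c1O)C(=O)C[C@@H](c1ccc(O[Si](C)(C)C(C)(C)C)cc1)O2
A4 | alternative 2 | (2S)-2-{4-[(tert-butyldimethylsilyl)oxy]phenyl}-6-(2-diazoacetyl)-2,3-dihydro-4H-pyran-4-one | [N-]=[N+]=CC(=O)C1=CC(=O)C[C@@H](c2ccc(O[Si](C)(C)C(C)(C)C)cc2)O1
A5 | alternative 2 | {[(3E,5S)-5,9-dimethyldeca-3,8-dien-1-yn-1-yl]oxy}tri(propan-2-yl)silane | CC(C)=CCC[C@H](C)/C=C/C#CO[Si](C(C)C)(C(C)C)C(C)C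
A6 | alternative 3 | 4-[(2R)-6-bromo-3-formyl-5,7-dimethoxy-2H-chromen-2-yl]phenyl 2,2-dimethylpropanoate | COc1cc2c(c(OC)c1Br)C=C(C=O)[C@@H](c1ccc(OC(=O)C(C)(C)C)cc1)O2
A7 | alternative 3 | 3-bromo-6-hydroxy-2,4-dimethoxybenzaldehyde | COc1cc(O)c(C=O)c(OC)c1Br
A8 | alternative 3 | 4-[(1E)-3-oxoprop-1-en-1-yl]phenyl 2,2-dimethylpropanoate | CC(C)(C)C(=O)Oc1ccc(/C=C/C=O)cc1
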